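**Strategy.** The quinone ring is built, not decorated. Its six carbons (numbered as in 3-heneicosyl-5-methoxy-2-methyl-1,4-benzoquinone) are cut into a four-carbon unit, C4(=O)–C5(OMe)=C6(H)–C1(=O), supplied by methyl semisquarate, and a two-carbon unit, C2(Me)=C3(C21H43), supplied as a trisubstituted alkenyllithium. The key step is the thermal ring expansion of the resulting 4-alkenyl-4-hydroxycyclobutenone: 4π opening of the strained ring cleaves a C1–C4 bond that the target does not contain, the dienylketene closes by 6π electrocyclisation (new C1–C2 bond), and tautomerisation/oxidation gives the quinone. One operation closes the carbocycle and fixes both carbonyls and all four substituents with no regiochemical choice on an arene.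

Key step: step 5

Remark: the target has no stereocentre and no stereogenic double bond, so the request for a single enantiomer is met by the constitution alone; alkene geometry is specified for intermediates but is erased in the key step.

**Step 1**
Reactants: 1 dimethyl squarate (3,4-dimethoxycyclobut-3-ene-1,2-dione)
Product: 3 3-methoxycyclobut-3-ene-1,2-dione (methyl semisquarate), via hydroxycyclobutenone 2 (not isolated)
Conditions: LiAlH(OtBu)3 (1.05 equiv), THF, −78 → −20 °C; aq. HCl quench; crude 2, conc. aq. HCl (cat.), CH2Cl2, rt; used promptly
Reagents that add atoms: water, O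
Why: Selective 1,2-hydride transfer from the bulky aluminium hydride to one squarate carbonyl, then acid-mediated allylic 1,3-carbonyl transposition (ionisation at the carbinol, water attack at the methoxy-stabilised carbon, loss of methanol), is the established reduction/hydrolysis route from dialkyl squarates to semisquarate esters; the racemic carbinol centre of 2 disappears.

**Step 2**
Reactants: 4 1-bromodocosane
Product: 5 docosyltriphenylphosphonium bromide
Conditions: PPh3 (1.1 equiv), toluene, reflux, 48 h
Reagents that add atoms: triphenylphosphine, c1ccc(cc1)P(c1ccccc1)c1ccccc1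
Why: SN2 quaternisation of triphenylphosphine by a primary alkyl bromide (phosphonium salt formation for a Wittig reaction); no stereocentre is formed.

**Step 3**
Reactants: 5 docosyltriphenylphosphonium bromide; 6 acetaldehyde
Product: 10 (Z)-3-iodotetracos-2-ene, via ylide 7 (not isolated), via iodophosphonium iodide 8 (not isolated), via iodo ylide 9 (not isolated)
Conditions: n-BuLi (1.0 equiv), THF, 0 °C → rt; I2 (1.0 equiv), −78 °C; NaHMDS (1.0 equiv), −78 → −20 °C; CH3CHO (excess), −78 °C → rt
Reagents that add atoms: iodine, II
Why: Stork–Zhao-type iodo-olefination: ylide 7 is iodinated at carbon, deprotonated to the α-iodo ylide 9, and its kinetically controlled Wittig reaction with acetaldehyde should place the aldehyde methyl cis to iodine (Z), a geometry of no consequence for the target because this carbon becomes a ring carbon in step 5.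

**Step 4**
Reactants: 10 (Z)-3-iodotetracos-2-ene; 3 3-methoxycyclobut-3-ene-1,2-dione
Product: 12 4-hydroxy-3-methoxy-4-[(Z)-tetracos-2-en-3-yl]cyclobut-2-en-1-one (racemic), via alkenyllithium 11 (not isolated)
Conditions: 10, t-BuLi (2.0 equiv), Et2O, −78 °C; cannulate into 3 (1.2 equiv), THF, −78 °C; sat. aq. NH4Cl at −78 °C
Reagents that add atoms: none
Why: Iodine–lithium exchange with retention of alkene geometry gives 11, which as a hard nucleophile should add 1,2 to the ketone-like carbonyl of 3 flanked by the methoxy-bearing carbon, the other carbonyl being deactivated as a vinylogous ester (the rule followed by organolithium additions to 3-alkoxycyclobutenediones); the carbinol centre forms racemic and is destroyed in step 5.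

**Step 5**
Reactants: 12 4-hydroxy-3-methoxy-4-[(Z)-tetracos-2-en-3-yl]cyclobut-2-en-1-one
Product: 16 3-heneicosyl-5-methoxy-2-methylcyclohexa-2,5-diene-1,4-dione (target), via dienylketene 13 (not isolated), via cyclohexadienone 14 (not isolated), via hydroquinone 15 (not isolated)
Conditions: degassed p-xylene (0.02 M), 138 °C, Ar; cool; then Ag2O (2 equiv), Na2SO4, Et2O, rt
Reagents that add atoms: none
Why: Thermal conrotatory 4π ring opening of the cyclobutenone cleaves the carbonyl–carbinol σ-bond to give dienylketene 13, whose ketene carbon and methyl-bearing alkene terminus join in a disrotatory 6π electrocyclisation (six-membered carbocycle) to dienone 14, which enolises to hydroquinone 15 and is oxidised by Ag2O. The closest known reaction type is the thermal ring expansion of 4-alkenyl- and 4-aryl-4-hydroxycyclobutenones to hydroquinones and quinones (Moore rearrangement). The selectivity required is torquoselectivity in the ring opening: the hydroxyl donor should rotate outward, which turns the alkenyl group inward and cis to the ketene as closure demands. The methyl group of the (Z)-alkene points inward during closure, which should be tolerated because the ketene terminus is sp-hybridised and unsubstituted (dienylketenes with a fully substituted terminus are known to close to 6,6-disubstituted dienones). The only stereocentres (C4 of 12, C6 of 14) are transient and vanish on aromatisation, as the achiral target requires. Regiochemistry is a matter of connectivity, not selectivity: OMe and H arrive on the four-carbon unit, C21H43 and Me on the alkene, each already in its final position.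

**Compound list**
1 | dimethyl squarate (3,4-dimethoxycyclobut-3-ene-1,2-dione) | COC1=C(OC)C(=O)C1=O | starting material
2 | 4-hydroxy-2,3-dimethoxycyclobut-2-en-1-one (racemic) | COC1=C(OC)C(O)C1=O | intermediate
3 | 3-methoxycyclobut-3-ene-1,2-dione (methyl semisquarate) | COC1=CC(=O)C1=O | intermediate
4 | 1-bromodocosane | CCCCCCCCCCCCCCCCCCCCCCBr | starting material
5 | docosyltriphenylphosphonium bromide | CCCCCCCCCCCCCCCCCCCCCC[P+](c1ccccc1)(c1ccccc1)c1ccccc1.[Br-] | intermediate
6 | acetaldehyde | CC=O | starting material
7 | docosylidenetriphenylphosphorane | CCCCCCCCCCCCCCCCCCCCCC=P(c1ccccc1)(c1ccccc1)c1ccccc1 | intermediate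
8 | (1-iododocosyl)triphenylphosphonium iodide (racemic) | CCCCCCCCCCCCCCCCCCCCCC(I)[P+](c1ccccc1)(c1ccccc1)c1ccccc1.[I-] | intermediate
9 | (1-iododocosylidene)triphenylphosphorane | CCCCCCCCCCCCCCCCCCCCCC(I)=P(c1ccccc1)(c1ccccc1)c1ccccc1 | intermediate
10 | (Z)-3-iodotetracos-2-ene | C/C=C(\I)CCCCCCCCCCCCCCCCCCCCC | intermediate
11 | (E)-tetracos-2-en-3-yllithium (Li cis to the C1 methyl) | C/C=C(\[Li])CCCCCCCCCCCCCCCCCCCCC | intermediate
12 | 4-hydroxy-3-methoxy-4-[(Z)-tetracos-2-en-3-yl]cyclobut-2-en-1-one (racemic) | C/C=C(\C1(O)C(OC)=CC1=O)CCCCCCCCCCCCCCCCCCCCC | intermediate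
13 | (3Z,5Z)-5-heneicosyl-4-hydroxy-3-methoxyhepta-1,3,5-trien-1-one (dienylketene) | O=C=C/C(OC)=C(O)\C(CCCCCCCCCCCCCCCCCCCCC)=C/C | intermediate
14 | 5-heneicosyl-4-hydroxy-3-methoxy-6-methylcyclohexa-2,4-dien-1-one (racemic) | O=C1C=C(OC)C(O)=C(CCCCCCCCCCCCCCCCCCCCC)C1C | intermediate
15 | 3-heneicosyl-5-methoxy-2-methylbenzene-1,4-diol | Cc1c(O)cc(OC)c(O)c1CCCCCCCCCCCCCCCCCCCCC | intermediate
16 | 3-heneicosyl-5-methoxy-2-methylcyclohexa-2,5-diene-1,4-dione (CNP0104330.0) | CCCCCCCCCCCCCCCCCCCCCC1=C(C)C(=O)C=C(OC)C1=O | target

**Step count.** Total: 5 steps. Longest linear sequence: 4 steps (steps 2, 3, 4, 5 from 1-bromodocosane 4); step 1 is a one-step branch.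

**Steps most likely to fail**

Step 4. The alkenyllithium may attack the wrong carbonyl of 3 (the vinylogous-ester carbonyl next to the ring CH), which would lead to the regioisomeric quinone. Conjugate addition at the CH terminus or precipitation of the waxy iodide at −78 °C could also lower conversion. The fallback sets out from 4 and 3 and returns at 15; it exchanges the roles of the two alkene carbons instead of fighting the site preference. Kornblum oxidation of 4 (DMSO, NaHCO3, 130 °C) should give docosanal F1. Iodo-olefination of F1 with (1-iodoethylidene)triphenylphosphorane (made in the flask from ethyltriphenylphosphonium bromide, n-BuLi, I2, NaHMDS) should give (Z)-2-iodotetracos-2-ene F2. Exchange with t-BuLi should give (E)-tetracos-2-en-2-yllithium F3. Addition of F3 to 3 at the carbonyl next to the ring CH would give 4-hydroxy-2-methoxy-4-[(Z)-tetracos-2-en-2-yl]cyclobut-2-en-1-one F4. Thermolysis of F4 under the conditions of step 5 would then open and close to the same hydroquinone 15, because Me and C21H43 have changed places together with OMe and H. If no clean 1,2-addition can be obtained at either carbonyl, the fallback for step 5 bypasses 3 altogether.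

Step 5. The ring may open with the hydroxyl inward, after which the ketene is trapped as a butenolide. Alternatively the ketene may oligomerise if closure against the inward methyl is slow. The fallback sets out from 10 and returns at 16; it replaces the hydroxycyclobutenone by a hydroxyl-free ketene benzannulation. Alkenyllithium 11 (from 10) is acylated with N-methoxy-N-methylacetamide to (Z)-3-heneicosylpent-3-en-2-one F5. Trifluoroacetylation (LiHMDS, CF3CO2CH2CF3, −78 °C) should give (Z)-1,1,1-trifluoro-5-heneicosylhept-5-ene-2,4-dione F6. Detrifluoroacetylative diazo transfer (MsN3, Et3N, H2O, MeCN) should give (Z)-1-diazo-3-heneicosylpent-3-en-2-one F7. Irradiation of F7 with excess methoxyacetylene, then warming to 80 °C, should give 3-heneicosyl-5-methoxy-2-methylphenol F8 (photochemical Wolff rearrangement, [2+2] cycloaddition, 4π opening, 6π closure; Danheiser benzannulation). Oxidation of F8 at the free para position (Fremy's salt, or salcomine/O2 in DMF) should give 16.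

Step 3. The ylide may be iodinated incompletely (giving tetracos-2-ene after olefination) or twice, and volatile, enolisable acetaldehyde may be lost. The fallback sets out from 6 and returns at 11; it replaces the olefination by an sp2–sp3 cross-coupling. Acetaldehyde 6 with CBr4/PPh3 (CH2Cl2, 0 °C) should give 1,1-dibromoprop-1-ene F9. Palladium-catalysed trans-selective Negishi mono-alkylation of F9 with heneicosylzinc bromide should give (Z)-3-bromotetracos-2-ene F10. The zinc reagent is made in the flask from 1-bromoheneicosane, assumed to be commercial; the catalyst is PdCl2(DPEphos) in THF. Bromine–lithium exchange of F10 (t-BuLi, −78 °C) gives the same alkenyllithium 11.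

**Further compounds**
F1 | step 4 | docosanal | CCCCCCCCCCCCCCCCCCCCCC=O
F2 | step 4 | (Z)-2-iodotetracos-2-ene | I/C(C)=C\CCCCCCCCCCCCCCCCCCCCC
F3 | step 4 | (E)-tetracos-2-en-2-yllithium | [Li]/C(C)=C\CCCCCCCCCCCCCCCCCCCCC
F4 | step 4 | 4-hydroxy-2-methoxy-4-[(Z)-tetracos-2-en-2-yl]cyclobut-2-en-1-one (racemic) | O=C1C(OC)=CC1(O)/C(C)=C\CCCCCCCCCCCCCCCCCCCCC
F5 | step 5 | (Z)-3-heneicosylpent-3-en-2-one | C/C=C(\C(C)=O)CCCCCCCCCCCCCCCCCCCCC
F6 | step 5 | (Z)-1,1,1-trifluoro-5-heneicosylhept-5-ene-2,4-dione | C/C=C(\C(=O)CC(=O)C(F)(F)F)CCCCCCCCCCCCCCCCCCCCC
F7 | step 5 | (Z)-1-diazo-3-heneicosylpent-3-en-2-one | C/C=C(\C(=O)C=[N+]=[N-])CCCCCCCCCCCCCCCCCCCCC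
F8 | step 5 | 3-heneicosyl-5-methoxy-2-methylphenol | Cc1c(O)cc(OC)cc1CCCCCCCCCCCCCCCCCCCCC
F9 | step 3 | 1,1-dibromoprop-1-ene | CC=C(Br)Br
F10 | step 3 | (Z)-3-bromotetracos-2-ene | C/C=C(\Br)CCCCCCCCCCCCCCCCCCCCC
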